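## Analysis of the target

The target is a 2-arylbenzofuran. Its benzofuran (O1, C2, C3, C3a, C4–C7, C7a; ring A is the benzene ring, ring B the furan) carries free hydroxyls at C4 and C6 and a 2-methylbut-3-en-2-yl group at C7. C2 is bonded to C5' of a 7'-hydroxy-2',2'-dimethylchroman (ring C is its benzene ring, ring D the dihydropyran). There is no stereocentre and no stereogenic double bond, so every problem is one of regiochemistry and functional-group tolerance. The sensitive elements are three free phenols on electron-rich rings, the benzofuran C2=C3 bond, and the 1,1-dimethylallyl group ortho to the C6 hydroxyl, which can close to a dihydrofuran in strong acid and can drift sigmatropically on long heating. Hydrogenation is excluded once a prenyl-type alkene is present. The quaternary benzylic carbon at C7 cannot be made by direct C-alkylation, which would give the linear 3,3-dimethylallyl connectivity. In ring C the benzofuranyl group at C5' is meta to both oxygens (on C7' and C8a') and ortho to the alkyl carbon C4a', so electrophilic substitution of a resorcinol-type chroman cannot place it. The strategy rests on this ring: oxygens at C7' and C8a' in a 1,3 relation, next to the adjacent carbon-substituted positions C4a' and C5', which is the pattern left when an acetoacetate-derived 1,1,3-trioxygenated butadiene adds to a disubstituted alkyne.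

## Retrosynthetic reasoning

**Target 28 to 27.** The last disconnection is cleavage of the acetal protecting group on O4. One protecting group is kept on O4 to the end so that O4 and O6 stay distinguishable through the rearrangement that sets C7. The forward step must free a phenol without protonating the vinyl group next to the C6 hydroxyl.

**27 to 25.** The C7–C(quaternary) bond is cut, returning the allyl unit to O6 as the 3-methylbut-2-enyl ether of 25. A [3,3] shift is the one reliable way to bond the tertiary allyl terminus to an arene carbon. It also lets the ether serve as the O6 protecting group through the whole route. The forward step has to choose C7 over C5.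

**25 to 22 to 21.** The C4' methylene is traced back to a carbonyl through the sulfonylhydrazone 22. The carbonyl is the price of the activating group in the ring-forming step. It is removed by a non-acidic, non-hydrogenative method, since the allyl ether, the acetal and the benzofuran all have to survive.

**21 to 20.** The O1'–C2' bond of ring D is cut, giving the phenol–enone 20. The forward reaction is conjugate addition of the C8a' hydroxyl to a β,β-dimethyl enone. Ring D then needs no separate carbon–carbon bond, because C4', C3', C2' and both methyls are already in the acyl group.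

**20 to 18 and 4.** This is the key disconnection. Ring C is cut at C5'–C6' and C4a'–C8a', giving ynone 18 and diene 4. It is made here because it builds the 1,3,5-pattern of ring C from acyclic carbons with the regiochemistry fixed by polarity, and it forms the hindered C2–C5' link as an ordinary alkyne–arene bond. The forward step has to deliver the diene methylene to the alkyne carbon that bears the benzofuran and then aromatise by loss of the methoxy and silyl groups.

**18 to 17 to 14 and 15; 14 to 13 to 11.** The ynone is cut between the alkyne and the carbinol carbon, giving alkyne 14 and 3-methylbut-2-enal 15, with an oxidation of alcohol 17 in between. Direct acylation of 14 with the corresponding acid chloride under amine base and zerovalent palladium was set aside. γ-Deprotonation of that acid chloride to a vinylketene would move the double bond out of conjugation, and the metal could ionise the allylic aryl ether. Alkyne 14 comes by one-carbon homologation of aldehyde 13, and the formyl carbon is placed at C2 of benzofuran 11 by deprotonation at its most acidic C–H position.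

**11 to 8 to 7 to 5 and 6.** Ring A and ring B are bought together as benzofuranone 5. Its two hydroxyls differ because O4 is hydrogen-bonded to the C3 carbonyl and O6 is the more acidic, para-related one. O6 is therefore alkylated with 6 first, O4 is then protected, and the C3 carbonyl is removed by reduction and elimination to aromatise ring B.

**4 to 2 to 1.** The diene is the doubly silylated dienol form of methyl acetoacetate 1, reached by two successive enol silylations.

## Alternatives that were turned down

**Alternative 1:** Here the benzofuran C3–C3a bond is disconnected, leading back to the flavanone A2 (7-(benzyloxy)-2-[2,2-dimethyl-7-(tosyloxy)chroman-5-yl]-5-(tosyloxy)chroman-4-one).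
- Forward key step: a trivalent iodine diacetate oxidant with acid in an orthoester solvent makes ring A migrate from C4 to C3, contracting the pyranone to the trans dihydrobenzofuran ester A1 (methyl trans-6-(benzyloxy)-2-[2,2-dimethyl-7-(tosyloxy)chroman-5-yl]-4-(tosyloxy)-2,3-dihydrobenzofuran-3-carboxylate).
- For it: A2 comes from a convergent aldol condensation and ring closure. The ring A oxygens are differentiated by chelation in an acetophenone, which is more secure than the selective alkylation used in the chosen route.
- Against it: the chroman half must be supplied as a 5-formyl chroman, so the meta-substituted ring C is still unmade. A1 carries an extra ester carbon and a saturated C2–C3 bond, which cost hydrolysis, decarboxylation and dehydrogenation. The sulfonates that shield ring A from the oxidant also lower its migratory aptitude. The benzyl group has to be removed before any alkene is introduced.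
- Comparison: the chosen route also carries a superfluous atom, the C4' carbonyl oxygen, but it makes the hard ring itself and has fewer steps after the key step.

**Alternative 2:** Here the furan C2–C3 bond is disconnected, leading back to the benzyl aryl ether aldehyde A4 (2-{[7-(methoxymethoxy)-2,2-dimethylchroman-5-yl]methoxy}-4,6-bis(methoxymethoxy)-3-(2-methylbut-3-en-2-yl)benzaldehyde).
- Forward key step: a phosphazene superbase removes a proton from the ArCH2O carbon, the carbanion adds to the ortho aldehyde and water is lost, giving the tris-acetal A3 (2-[7-(methoxymethoxy)-2,2-dimethylchroman-5-yl]-4,6-bis(methoxymethoxy)-7-(2-methylbut-3-en-2-yl)benzofuran).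
- For it: it is the most convergent plan, and its endgame is shorter than the chosen one, with only one deprotection after the ring closure and the C7 group already in place.
- Against it: the carbanion has no stabilising group beyond an electron-rich arene, so [1,2]-Wittig rearrangement and deprotonation elsewhere compete. The ether oxygen of A4 lies between a formyl group and a tertiary alkyl group, so making that ether is itself difficult. The chroman-5-ylmethyl electrophile again requires the meta-substituted ring C.
- Comparison: the chosen route gives up the late convergence but places its risk in a cycloaddition whose polarity is unambiguous.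

**Alternative 3:** Here ring A is disconnected at C4–C5, C6–C7 and C3a–C4, leading back to the furyl diazoketone A6 (2-diazo-1-{5-[7-(methoxymethoxy)-2,2-dimethylchroman-5-yl]furan-2-yl}ethan-1-one) and the silyloxyalkyne A7 (ethynyloxy(triisopropyl)silane).
- Forward key step: photochemical Wolff rearrangement gives a furylketene, which adds A7 to a cyclobutenone. This opens to a dienylketene and closes onto furan C3 to give A5 (2-[7-(methoxymethoxy)-2,2-dimethylchroman-5-yl]-6-(triisopropylsilyloxy)benzofuran-4-ol).
- For it: O4 and O6 emerge differentiated by the mechanism, which is better than the chosen route's selective alkylation.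
- Against it: the arylfuran in A6 needs a cross-coupling at C5' of a preformed chroman, so the ring that is hard to buy is not addressed. A diazoketone, a photochemical step and a labile ynol ether are required. A5 still needs protection of O4, silyl removal and allylation before the same Claisen endgame.
- Comparison: both plans build one benzene ring pericyclically, but the chosen one builds ring C, which is not available, and buys ring A ready-made.

Key step: step 10

## Route

Remark on the chemistry: silyl enol ether 2 and diene 4 are taken as mixtures of double-bond isomers, and the racemic intermediates 9, 10, 17, 19, 23, 24 and 26 are drawn without configuration. None of these elements survives into the target.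

**Step 1**
Reactants: 1 methyl acetoacetate
Product: 2 methyl 3-(trimethylsilyloxy)but-2-enoate
Conditions: TMSCl, Et3N, hexane, rt
Reagents that add atoms: chlorotrimethylsilane, C[Si](C)(C)Cl
Why: O-silylation of the enol of a β-keto ester under amine base (silyl enol ether formation); the geometry is of no consequence.

**Step 2**
Reactants: 2 methyl 3-(trimethylsilyloxy)but-2-enoate
Product: 4 1-methoxy-1,3-bis(trimethylsilyloxy)buta-1,3-diene, via lithium dienolate 3 (not isolated)
Conditions: LiN(i-Pr)2, THF, −78 °C; TMSCl, −78 °C → rt; distillation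
Reagents that add atoms: chlorotrimethylsilane, C[Si](C)(C)Cl
Why: γ-Deprotonation of the vinylogous ester gives an extended dienolate that is silylated on oxygen, the standard preparation of 1-alkoxy-1,3-bis(silyloxy)dienes.

**Step 3**
Reactants: 5 4,6-dihydroxybenzofuran-3(2H)-one; 6 1-bromo-3-methylbut-2-ene (prenyl bromide)
Product: 7 4-hydroxy-6-[(3-methylbut-2-en-1-yl)oxy]benzofuran-3(2H)-one
Conditions: K2CO3 (1.05 equiv), 6 (1.05 equiv), DMF, 0 °C → rt
Reagents that add atoms: none
Why: Williamson etherification; the C6 hydroxyl, para-related to the carbonyl and not hydrogen-bonded, is the more acidic and is alkylated first, while the C4 hydroxyl is held by the C3 carbonyl.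

**Step 4**
Reactants: 7 4-hydroxy-6-[(3-methylbut-2-en-1-yl)oxy]benzofuran-3(2H)-one
Product: 8 4-(methoxymethoxy)-6-[(3-methylbut-2-en-1-yl)oxy]benzofuran-3(2H)-one
Conditions: MOMCl, i-Pr2NEt, CH2Cl2, 0 °C → rt
Reagents that add atoms: chloromethyl methyl ether, COCCl
Why: Acetal protection of the remaining phenol with a reactive alkoxymethyl chloride and a hindered amine, which does not enolise the C2 methylene.

**Step 5**
Reactants: 8 4-(methoxymethoxy)-6-[(3-methylbut-2-en-1-yl)oxy]benzofuran-3(2H)-one
Product: 11 4-(methoxymethoxy)-6-[(3-methylbut-2-en-1-yl)oxy]benzofuran, via dihydrobenzofuranol 9 (not isolated), via benzylic mesylate 10 (not isolated)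
Conditions: NaBH4, MeOH/THF, 0 °C; then MsCl, Et3N, CH2Cl2, 0 °C → rt
Reagents that add atoms: none
Why: Hydride reduction of the ketone followed by sulfonylation and elimination; the benzylic C3 position is flanked by three oxygen-bearing ring carbons, so the mesylate should ionise and lose the C2 proton readily to give the aromatic furan without acid.

**Step 6**
Reactants: 11 4-(methoxymethoxy)-6-[(3-methylbut-2-en-1-yl)oxy]benzofuran
Product: 13 4-(methoxymethoxy)-6-[(3-methylbut-2-en-1-yl)oxy]benzofuran-2-carbaldehyde, via 2-lithiobenzofuran 12 (not isolated)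
Conditions: n-BuLi, THF, −78 °C; DMF, −78 → 0 °C; aq NH4Cl
Reagents that add atoms: N,N-dimethylformamide, CN(C)C=O
Why: Deprotonation and formylation of a benzofuran at C2, its most acidic C–H bond; at −78 °C this kinetic lithiation should outpace acetal-directed metalation at C5 and deprotonation of the allylic ether.

**Step 7**
Reactants: 13 4-(methoxymethoxy)-6-[(3-methylbut-2-en-1-yl)oxy]benzofuran-2-carbaldehyde
Product: 14 2-ethynyl-4-(methoxymethoxy)-6-[(3-methylbut-2-en-1-yl)oxy]benzofuran
Conditions: dimethyl (1-diazo-2-oxopropyl)phosphonate, K2CO3, MeOH, 0 °C → rt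
Reagents that add atoms: dimethyl (1-diazo-2-oxopropyl)phosphonate, CC(=O)C(=[N+]=[N-])P(=O)(OC)OC
Why: Seyferth–Gilbert homologation with the Ohira–Bestmann reagent; the aldehyde is non-enolisable and the mild carbonate conditions leave both ethers untouched.

**Step 8**
Reactants: 14 2-ethynyl-4-(methoxymethoxy)-6-[(3-methylbut-2-en-1-yl)oxy]benzofuran; 15 3-methylbut-2-enal
Product: 17 1-{4-(methoxymethoxy)-6-[(3-methylbut-2-en-1-yl)oxy]benzofuran-2-yl}-5-methylhex-4-en-1-yn-3-ol, via lithium acetylide 16 (not isolated)
Conditions: n-BuLi, THF, −78 °C; 15, −78 → −20 °C; aq NH4Cl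
Reagents that add atoms: none
Why: 1,2-Addition of a lithium acetylide to an enal; the alkyne C–H is far more acidic than any other position, and the new carbinol centre is racemic and is destroyed in the next step.

**Step 9**
Reactants: 17 1-{4-(methoxymethoxy)-6-[(3-methylbut-2-en-1-yl)oxy]benzofuran-2-yl}-5-methylhex-4-en-1-yn-3-ol
Product: 18 1-{4-(methoxymethoxy)-6-[(3-methylbut-2-en-1-yl)oxy]benzofuran-2-yl}-5-methylhex-4-en-1-yn-3-one
Conditions: MnO2 (activated), CH2Cl2, rt
Reagents that add atoms: none
Why: Heterogeneous oxidation of an alcohol that is both propargylic and allylic; the neutral conditions avoid ionisation of this doubly activated carbinol.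

**Step 10**
Reactants: 18 1-{4-(methoxymethoxy)-6-[(3-methylbut-2-en-1-yl)oxy]benzofuran-2-yl}-5-methylhex-4-en-1-yn-3-one; 4 1-methoxy-1,3-bis(trimethylsilyloxy)buta-1,3-diene
Product: 20 1-(2,4-dihydroxy-6-{4-(methoxymethoxy)-6-[(3-methylbut-2-en-1-yl)oxy]benzofuran-2-yl}phenyl)-3-methylbut-2-en-1-one, via silylated cycloadduct 19 (not isolated)
Conditions: 4 (2.5 equiv), PhMe, 90 °C; then 0.5 M HCl, THF, 0 °C
Reagents that add atoms: none
Why: This is a normal-electron-demand [4+2] cycloaddition: diene 4 is raised in energy by three oxygen donors and has its largest HOMO coefficient on the unsubstituted methylene, while ynone 18 has its largest LUMO coefficient on the alkyne carbon β to the carbonyl, the one that bears the benzofuran. Bonding of the diene methylene to that carbon (C5'–C6') and of the ketene-acetal carbon to the acyl-bearing carbon (C4a'–C8a') gives the 1,4-cyclohexadiene 19, whether the bonds form in concert or stepwise through a Mukaiyama–Michael-type zwitterion that collapses to the same ring. Dilute acid then cleaves the silyl ethers, the hemiketal at C8a' loses methanol, and the resulting diketone tautomerises to the resorcinol-type ring C. The closest known reaction type is the cycloaddition–aromatisation of 1-alkoxy-1,3-bis(silyloxy)dienes with acetylenic ketones and esters to resorcinol derivatives. Ring C is closed as a six-membered carbocycle by an intermolecular cycloaddition that makes both ring bonds in one operation. The only stereocentre formed, the ketal carbon of 19, disappears on aromatisation, so no stereocontrol is needed. The step needs regioselectivity, and the conjugated carbonyl secures it by polarising the triple bond. Chemoselectivity follows because the enone double bond is disubstituted at its β-carbon and hindered, and the allyl ether alkene is unactivated.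

**Step 11**
Reactants: 20 1-(2,4-dihydroxy-6-{4-(methoxymethoxy)-6-[(3-methylbut-2-en-1-yl)oxy]benzofuran-2-yl}phenyl)-3-methylbut-2-en-1-one
Product: 21 7-hydroxy-5-{4-(methoxymethoxy)-6-[(3-methylbut-2-en-1-yl)oxy]benzofuran-2-yl}-2,2-dimethylchroman-4-one
Conditions: K2CO3, MeOH, rt → 40 °C
Reagents that add atoms: none
Why: 6-endo-trig oxa-Michael addition of the ortho phenoxide to the β,β-dimethyl enone, the usual closure of 2'-hydroxyaryl 2-methylprop-1-enyl ketones to 2,2-dimethylchroman-4-ones; only the hydroxyl ortho to the acyl group can reach the β-carbon, and any material that has already cyclised during the acidic work-up of step 10 converges on the same product.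

**Step 12**
Reactants: 21 7-hydroxy-5-{4-(methoxymethoxy)-6-[(3-methylbut-2-en-1-yl)oxy]benzofuran-2-yl}-2,2-dimethylchroman-4-one
Product: 22 (E)-N'-(7-hydroxy-5-{4-(methoxymethoxy)-6-[(3-methylbut-2-en-1-yl)oxy]benzofuran-2-yl}-2,2-dimethylchroman-4-ylidene)-4-methylbenzenesulfonohydrazide
Conditions: TsNHNH2, EtOH, AcOH (cat.), 70 °C
Reagents that add atoms: 4-methylbenzenesulfonohydrazide, Cc1ccc(cc1)S(=O)(=O)NN
Why: Condensation of a chroman-4-one with a sulfonylhydrazide under weak acid, which the acetal tolerates; the sulfonamide nitrogen should point towards the C3' methylene and away from the peri benzofuranyl group, and either geometry is reduced alike.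

**Step 13**
Reactants: 22 (E)-N'-(7-hydroxy-5-{4-(methoxymethoxy)-6-[(3-methylbut-2-en-1-yl)oxy]benzofuran-2-yl}-2,2-dimethylchroman-4-ylidene)-4-methylbenzenesulfonohydrazide
Product: 25 5-{4-(methoxymethoxy)-6-[(3-methylbut-2-en-1-yl)oxy]benzofuran-2-yl}-2,2-dimethylchroman-7-ol, via N-boryl hydrazine 23 (not isolated), via alkyl diazene 24 (not isolated)
Conditions: catecholborane (3 equiv), CHCl3, 0 °C → rt; then NaOAc·3H2O, reflux
Reagents that add atoms: none
Why: Reductive deoxygenation of a tosylhydrazone: the borane adds hydride to C4' (the phenol is taken up as its borate ester by a further equivalent), acetate then releases sulfinate to give the diazene, which loses nitrogen to leave the methylene. The conditions are neither acidic nor hydrogenative, so the acetal, the allyl ether and the benzofuran should survive.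

**Step 14**
Reactants: 25 5-{4-(methoxymethoxy)-6-[(3-methylbut-2-en-1-yl)oxy]benzofuran-2-yl}-2,2-dimethylchroman-7-ol
Product: 27 2-(7-hydroxy-2,2-dimethylchroman-5-yl)-4-(methoxymethoxy)-7-(2-methylbut-3-en-2-yl)benzofuran-6-ol, via cyclohexadienone 26 (not isolated)
Conditions: PhNEt2, 190 °C, Ar, sealed tube
Reagents that add atoms: none
Why: Aromatic Claisen rearrangement: the [3,3] shift bonds the dimethyl-substituted allyl terminus to the ortho carbon and dienone 26 tautomerises to the phenol. C7 should be preferred over C5 because the C6–C7 bond of a benzofuran has the higher π-bond order and C5 is crowded by the neighbouring acetal oxygen.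

**Step 15**
Reactants: 27 2-(7-hydroxy-2,2-dimethylchroman-5-yl)-4-(methoxymethoxy)-7-(2-methylbut-3-en-2-yl)benzofuran-6-ol
Product: 28 2-(7-hydroxy-2,2-dimethylchroman-5-yl)-7-(2-methylbut-3-en-2-yl)benzofuran-4,6-diol (CNP0300714.0)
Conditions: 2 M HCl, MeOH/THF, 40 °C
Reagents that add atoms: none
Why: Acid-catalysed transacetalisation of an aryl methoxymethyl ether to methanol; dilute acid at this temperature should not protonate the monosubstituted vinyl group, so the reverse-prenyl unit next to the C6 hydroxyl should stay open.

## Compound list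

1 | methyl acetoacetate | COC(=O)CC(C)=O | starting material
2 | methyl 3-(trimethylsilyloxy)but-2-enoate (mixture of double-bond isomers) | COC(=O)C=C(C)O[Si](C)(C)C | intermediate
3 | lithium 1-methoxy-3-(trimethylsilyloxy)buta-1,3-dien-1-olate | [Li]OC(OC)=CC(=C)O[Si](C)(C)C | intermediate
4 | 1-methoxy-1,3-bis(trimethylsilyloxy)buta-1,3-diene (mixture of double-bond isomers) | C=C(O[Si](C)(C)C)C=C(OC)O[Si](C)(C)C | intermediate
5 | 4,6-dihydroxybenzofuran-3(2H)-one | O=C1COc2cc(O)cc(O)c12 | starting material
6 | 1-bromo-3-methylbut-2-ene (prenyl bromide) | CC(C)=CCBr | starting material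
7 | 4-hydroxy-6-[(3-methylbut-2-en-1-yl)oxy]benzofuran-3(2H)-one | O=C1COc2cc(OCC=C(C)C)cc(O)c12 | intermediate
8 | 4-(methoxymethoxy)-6-[(3-methylbut-2-en-1-yl)oxy]benzofuran-3(2H)-one | O=C1COc2cc(OCC=C(C)C)cc(OCOC)c12 | intermediate
9 | 4-(methoxymethoxy)-6-[(3-methylbut-2-en-1-yl)oxy]-2,3-dihydrobenzofuran-3-ol (racemic) | OC1COc2cc(OCC=C(C)C)cc(OCOC)c12 | intermediate
10 | 4-(methoxymethoxy)-6-[(3-methylbut-2-en-1-yl)oxy]-2,3-dihydrobenzofuran-3-yl methanesulfonate (racemic) | CS(=O)(=O)OC1COc2cc(OCC=C(C)C)cc(OCOC)c12 | intermediate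
11 | 4-(methoxymethoxy)-6-[(3-methylbut-2-en-1-yl)oxy]benzofuran | COCOc1cc(OCC=C(C)C)cc2occc12 | intermediate
12 | 2-lithio-4-(methoxymethoxy)-6-[(3-methylbut-2-en-1-yl)oxy]benzofuran | [Li]c1cc2c(OCOC)cc(OCC=C(C)C)cc2o1 | intermediate
13 | 4-(methoxymethoxy)-6-[(3-methylbut-2-en-1-yl)oxy]benzofuran-2-carbaldehyde | O=Cc1cc2c(OCOC)cc(OCC=C(C)C)cc2o1 | intermediate
14 | 2-ethynyl-4-(methoxymethoxy)-6-[(3-methylbut-2-en-1-yl)oxy]benzofuran | C#Cc1cc2c(OCOC)cc(OCC=C(C)C)cc2o1 | intermediate
15 | 3-methylbut-2-enal | CC(C)=CC=O | starting material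
16 | lithium {4-(methoxymethoxy)-6-[(3-methylbut-2-en-1-yl)oxy]benzofuran-2-yl}acetylide | [Li]C#Cc1cc2c(OCOC)cc(OCC=C(C)C)cc2o1 | intermediate
17 | 1-{4-(methoxymethoxy)-6-[(3-methylbut-2-en-1-yl)oxy]benzofuran-2-yl}-5-methylhex-4-en-1-yn-3-ol (racemic) | CC(C)=CC(O)C#Cc1cc2c(OCOC)cc(OCC=C(C)C)cc2o1 | intermediate
18 | 1-{4-(methoxymethoxy)-6-[(3-methylbut-2-en-1-yl)oxy]benzofuran-2-yl}-5-methylhex-4-en-1-yn-3-one | CC(C)=CC(=O)C#Cc1cc2c(OCOC)cc(OCC=C(C)C)cc2o1 | intermediate
19 | 1-(6-methoxy-2-{4-(methoxymethoxy)-6-[(3-methylbut-2-en-1-yl)oxy]benzofuran-2-yl}-4,6-bis(trimethylsilyloxy)cyclohexa-1,4-dien-1-yl)-3-methylbut-2-en-1-one (racemic) | COC1(O[Si](C)(C)C)C=C(O[Si](C)(C)C)CC(c2cc3c(OCOC)cc(OCC=C(C)C)cc3o2)=C1C(=O)C=C(C)C | intermediate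
20 | 1-(2,4-dihydroxy-6-{4-(methoxymethoxy)-6-[(3-methylbut-2-en-1-yl)oxy]benzofuran-2-yl}phenyl)-3-methylbut-2-en-1-one | CC(C)=CC(=O)c1c(O)cc(O)cc1-c1cc2c(OCOC)cc(OCC=C(C)C)cc2o1 | intermediate
21 | 7-hydroxy-5-{4-(methoxymethoxy)-6-[(3-methylbut-2-en-1-yl)oxy]benzofuran-2-yl}-2,2-dimethylchroman-4-one | CC(C)=CCOc1cc(OCOC)c2cc(-c3cc(O)cc4c3C(=O)CC(C)(C)O4)oc2c1 | intermediate
22 | (E)-N'-(7-hydroxy-5-{4-(methoxymethoxy)-6-[(3-methylbut-2-en-1-yl)oxy]benzofuran-2-yl}-2,2-dimethylchroman-4-ylidene)-4-methylbenzenesulfonohydrazide | CC(C)=CCOc1cc(OCOC)c2cc(-c3cc(O)cc4c3/C(=N/NS(=O)(=O)c3ccc(C)cc3)CC(C)(C)O4)oc2c1 | intermediate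
23 | N'-(1,3,2-benzodioxaborol-2-yl)-N'-[7-(1,3,2-benzodioxaborol-2-yloxy)-5-{4-(methoxymethoxy)-6-[(3-methylbut-2-en-1-yl)oxy]benzofuran-2-yl}-2,2-dimethylchroman-4-yl]-4-methylbenzenesulfonohydrazide (racemic) | CC(C)=CCOc1cc(OCOC)c2cc(-c3cc(OB5Oc6ccccc6O5)cc4c3C(N(B5Oc6ccccc6O5)NS(=O)(=O)c3ccc(C)cc3)CC(C)(C)O4)oc2c1 | intermediate
24 | 4-diazenyl-5-{4-(methoxymethoxy)-6-[(3-methylbut-2-en-1-yl)oxy]benzofuran-2-yl}-2,2-dimethylchroman-7-ol (racemic) | CC(C)=CCOc1cc(OCOC)c2cc(-c3cc(O)cc4c3C(N=N)CC(C)(C)O4)oc2c1 | intermediate
25 | 5-{4-(methoxymethoxy)-6-[(3-methylbut-2-en-1-yl)oxy]benzofuran-2-yl}-2,2-dimethylchroman-7-ol | CC(C)=CCOc1cc(OCOC)c2cc(-c3cc(O)cc4c3CCC(C)(C)O4)oc2c1 | intermediate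
26 | 2-(7-hydroxy-2,2-dimethylchroman-5-yl)-4-(methoxymethoxy)-7-(2-methylbut-3-en-2-yl)benzofuran-6(7H)-one (racemic) | C=CC(C)(C)C1C(=O)C=C(OCOC)C2=C1OC(=C2)c1cc(O)cc2c1CCC(C)(C)O2 | intermediate
27 | 2-(7-hydroxy-2,2-dimethylchroman-5-yl)-4-(methoxymethoxy)-7-(2-methylbut-3-en-2-yl)benzofuran-6-ol | C=CC(C)(C)c1c(O)cc(OCOC)c2cc(-c3cc(O)cc4c3CCC(C)(C)O4)oc12 | intermediate
28 | 2-(7-hydroxy-2,2-dimethylchroman-5-yl)-7-(2-methylbut-3-en-2-yl)benzofuran-4,6-diol (CNP0300714.0) | C=CC(C)(C)c1c(O)cc(O)c2cc(-c3cc(O)cc4c3CCC(C)(C)O4)oc12 | target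

## Step count and least certain steps

Total: 15 steps. Longest linear sequence: 13 steps (5 to 28, steps 3–15). The diene branch (steps 1–2) joins at step 10.

**Step 10 (key step).**
- What may go wrong: the diene may react through its C4 and C2 carbons (conjugate addition, then aldol closure onto the ketone carbonyl), giving a salicylate-type ring instead of the resorcinol. The diene may lose its silyl groups before it adds. Addition may be slow, because the benzofuranyl donor lowers the electrophilicity of the triple bond.
- Fallback: it sets out from benzofuran 11 and returns at chromanone 21, giving up ring construction for a cross-coupling. Compound 11 would be lithiated at C2 and quenched with an isopropoxy pinacolborane to give 2-{4-(methoxymethoxy)-6-[(3-methylbut-2-en-1-yl)oxy]benzofuran-2-yl}-4,4,5,5-tetramethyl-1,3,2-dioxaborolane F1. Separately, Friedel–Crafts acylation and cyclisation of benzene-1,3,5-triol with 3-methylbut-2-enoic acid would give 5,7-dihydroxy-2,2-dimethylchroman-4-one F2. Silylation at the non-chelated O7 (TBSCl, imidazole) would give 7-(tert-butyldimethylsilyloxy)-5-hydroxy-2,2-dimethylchroman-4-one F3, and triflation of the chelated O5 (Tf2O, pyridine) would give 7-(tert-butyldimethylsilyloxy)-2,2-dimethyl-4-oxochroman-5-yl trifluoromethanesulfonate F4. Suzuki–Miyaura coupling of F1 with F4 (Pd(PPh3)4, K3PO4, dioxane/H2O) would give 7-(tert-butyldimethylsilyloxy)-5-{4-(methoxymethoxy)-6-[(3-methylbut-2-en-1-yl)oxy]benzofuran-2-yl}-2,2-dimethylchroman-4-one F5, and Bu4NF would then release 21.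

**Step 13.**
- What may go wrong: hydride transfer to the C=N bond may be slow, since it is deactivated by the para oxygen and screened by the peri benzofuranyl group. Sulfinate may then be eliminated from unreduced hydrazone, leading to the chromene. Excess borane may also hydroborate the allyl ether alkene.
- Fallback: it sets out from 21 and returns at 25. NaBH4 in EtOH would reduce the ketone to 5-{4-(methoxymethoxy)-6-[(3-methylbut-2-en-1-yl)oxy]benzofuran-2-yl}-2,2-dimethylchroman-4,7-diol F6. Heating F6 with NaBH4 in aqueous NaOH/EtOH would let the C7' phenoxide expel hydroxide from C4' to give the para-quinone methide 5-{4-(methoxymethoxy)-6-[(3-methylbut-2-en-1-yl)oxy]benzofuran-2-yl}-2,2-dimethyl-2,3-dihydro-7H-chromen-7-one F7, which hydride reduces at C4' to 25. This is the known hydrogenolysis of para-hydroxybenzyl alcohols by borohydride in hot alkali.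

**Step 14.**
- What may go wrong: the allyl group may migrate to C5 instead of C7. The new phenol may transfer hydrogen to the allyl terminus, followed by skeletal drift of the side chain (abnormal Claisen pathway). The ether may also fragment to the phenol.
- Fallback: it sets out from 25 and returns at 27, trapping the rearranged phenol as an ester as it forms. Compound 25 would be acetylated (Ac2O, pyridine) to 5-{4-(methoxymethoxy)-6-[(3-methylbut-2-en-1-yl)oxy]benzofuran-2-yl}-2,2-dimethylchroman-7-yl acetate F8. Heating F8 in Ac2O/NaOAc/PhNEt2 would give 2-(7-acetoxy-2,2-dimethylchroman-5-yl)-4-(methoxymethoxy)-7-(2-methylbut-3-en-2-yl)benzofuran-6-yl acetate F9, and K2CO3 in MeOH would cleave both esters to 27. This answers the onward reactions but does not change the intrinsic C7/C5 preference.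

**Step 3.**
- What may go wrong: alkylation at both oxygens or at O4, and C-alkylation at the enolisable C2 methylene.
- Fallback: it sets out from 5 and returns at 8, differentiating the phenols with a bulky silyl group and no carbon electrophile. TIPSCl and imidazole in DMF would give 4-hydroxy-6-(triisopropylsilyloxy)benzofuran-3(2H)-one F10. MOMCl and i-Pr2NEt would give 4-(methoxymethoxy)-6-(triisopropylsilyloxy)benzofuran-3(2H)-one F11. Bu4NF buffered with AcOH would give 6-hydroxy-4-(methoxymethoxy)benzofuran-3(2H)-one F12, whose single phenol is alkylated with 6 and K2CO3 to give 8.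

**Step 15.**
- What may go wrong: acid-promoted addition of the C6 hydroxyl across the neighbouring vinyl group, closing a dihydrofuran, or acid degradation of the electron-rich benzofuran.
- Fallback: it sets out from 25 and returns at 28, reordering the endgame so that the last step is neutral. The acetal of 25 would be cleaved first (2 M HCl, MeOH/THF), while no reverse-prenyl group is present, to give 2-(7-hydroxy-2,2-dimethylchroman-5-yl)-6-[(3-methylbut-2-en-1-yl)oxy]benzofuran-4-ol F13. Thermal Claisen rearrangement of F13 in PhNEt2 would then give 28 directly. The allyl aryl ether has to survive the acid, and C7 selectivity would then rest on π-bond order alone.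

## Further compounds

F1 | step 10 | 2-{4-(methoxymethoxy)-6-[(3-methylbut-2-en-1-yl)oxy]benzofuran-2-yl}-4,4,5,5-tetramethyl-1,3,2-dioxaborolane | CC(C)=CCOc1cc(OCOC)c2cc(B3OC(C)(C)C(C)(C)O3)oc2c1
F2 | step 10 | 5,7-dihydroxy-2,2-dimethylchroman-4-one | CC1(C)CC(=O)c2c(O)cc(O)cc2O1
F3 | step 10 | 7-(tert-butyldimethylsilyloxy)-5-hydroxy-2,2-dimethylchroman-4-one | CC1(C)CC(=O)c2c(O)cc(O[Si](C)(C)C(C)(C)C)cc2O1
F4 | step 10 | 7-(tert-butyldimethylsilyloxy)-2,2-dimethyl-4-oxochroman-5-yl trifluoromethanesulfonate | CC1(C)CC(=O)c2c(OS(=O)(=O)C(F)(F)F)cc(O[Si](C)(C)C(C)(C)C)cc2O1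
F5 | step 10 | 7-(tert-butyldimethylsilyloxy)-5-{4-(methoxymethoxy)-6-[(3-methylbut-2-en-1-yl)oxy]benzofuran-2-yl}-2,2-dimethylchroman-4-one | CC(C)=CCOc1cc(OCOC)c2cc(-c3cc(O[Si](C)(C)C(C)(C)C)cc4c3C(=O)CC(C)(C)O4)oc2c1
F6 | step 13 | 5-{4-(methoxymethoxy)-6-[(3-methylbut-2-en-1-yl)oxy]benzofuran-2-yl}-2,2-dimethylchroman-4,7-diol (racemic) | CC(C)=CCOc1cc(OCOC)c2cc(-c3cc(O)cc4c3C(O)CC(C)(C)O4)oc2c1
F7 | step 13 | 5-{4-(methoxymethoxy)-6-[(3-methylbut-2-en-1-yl)oxy]benzofuran-2-yl}-2,2-dimethyl-2,3-dihydro-7H-chromen-7-one | CC(C)=CCOc1cc(OCOC)c2cc(C3=CC(=O)C=C4OC(C)(C)CC=C34)oc2c1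
F8 | step 14 | 5-{4-(methoxymethoxy)-6-[(3-methylbut-2-en-1-yl)oxy]benzofuran-2-yl}-2,2-dimethylchroman-7-yl acetate | CC(C)=CCOc1cc(OCOC)c2cc(-c3cc(OC(C)=O)cc4c3CCC(C)(C)O4)oc2c1
F9 | step 14 | 2-(7-acetoxy-2,2-dimethylchroman-5-yl)-4-(methoxymethoxy)-7-(2-methylbut-3-en-2-yl)benzofuran-6-yl acetate | C=CC(C)(C)c1c(OC(C)=O)cc(OCOC)c2cc(-c3cc(OC(C)=O)cc4c3CCC(C)(C)O4)oc12
F10 | step 3 | 4-hydroxy-6-(triisopropylsilyloxy)benzofuran-3(2H)-one | O=C1COc2cc(O[Si](C(C)C)(C(C)C)C(C)C)cc(O)c12
F11 | step 3 | 4-(methoxymethoxy)-6-(triisopropylsilyloxy)benzofuran-3(2H)-one | O=C1COc2cc(O[Si](C(C)C)(C(C)C)C(C)C)cc(OCOC)c12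
F12 | step 3 | 6-hydroxy-4-(methoxymethoxy)benzofuran-3(2H)-one | O=C1COc2cc(O)cc(OCOC)c12
F13 | step 15 | 2-(7-hydroxy-2,2-dimethylchroman-5-yl)-6-[(3-methylbut-2-en-1-yl)oxy]benzofuran-4-ol | CC(C)=CCOc1cc(O)c2cc(-c3cc(O)cc4c3CCC(C)(C)O4)oc2c1
A1 | alternative 1 | methyl trans-6-(benzyloxy)-2-[2,2-dimethyl-7-(tosyloxy)chroman-5-yl]-4-(tosyloxy)-2,3-dihydrobenzofuran-3-carboxylate (racemic, one enantiomer drawn) | COC(=O)[C@@H]1[C@@H](c2cc(OS(=O)(=O)c3ccc(C)cc3)cc3c2CCC(C)(C)O3)Oc2cc(OCc3ccccc3)cc(OS(=O)(=O)c3ccc(C)cc3)c12
A2 | alternative 1 | 7-(benzyloxy)-2-[2,2-dimethyl-7-(tosyloxy)chroman-5-yl]-5-(tosyloxy)chroman-4-one (racemic) | O=C1CC(c2cc(OS(=O)(=O)c3ccc(C)cc3)cc3c2CCC(C)(C)O3)Oc2cc(OCc3ccccc3)cc(OS(=O)(=O)c3ccc(C)cc3)c12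
A3 | alternative 2 | 2-[7-(methoxymethoxy)-2,2-dimethylchroman-5-yl]-4,6-bis(methoxymethoxy)-7-(2-methylbut-3-en-2-yl)benzofuran | C=CC(C)(C)c1c(OCOC)cc(OCOC)c2cc(-c3cc(OCOC)cc4c3CCC(C)(C)O4)oc12
A4 | alternative 2 | 2-{[7-(methoxymethoxy)-2,2-dimethylchroman-5-yl]methoxy}-4,6-bis(methoxymethoxy)-3-(2-methylbut-3-en-2-yl)benzaldehyde | C=CC(C)(C)c1c(OCOC)cc(OCOC)c(C=O)c1OCc1cc(OCOC)cc2c1CCC(C)(C)O2
A5 | alternative 3 | 2-[7-(methoxymethoxy)-2,2-dimethylchroman-5-yl]-6-(triisopropylsilyloxy)benzofuran-4-ol | Oc1cc(O[Si](C(C)C)(C(C)C)C(C)C)cc2oc(-c3cc(OCOC)cc4c3CCC(C)(C)O4)cc12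
A6 | alternative 3 | 2-diazo-1-{5-[7-(methoxymethoxy)-2,2-dimethylchroman-5-yl]furan-2-yl}ethan-1-one | [N-]=[N+]=CC(=O)c1ccc(-c2cc(OCOC)cc3c2CCC(C)(C)O3)o1
A7 | alternative 3 | ethynyloxy(triisopropyl)silane | C#CO[Si](C(C)C)(C(C)C)C(C)C
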